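**Retrosynthetic overview**

1. Ring D (oxepine) is opened at its enol-ether O–C(sp2) bond: the 2'-OH of ring B and a 2-bromo-3-methylbut-2-enyl group on chromone C3 are joined last by copper-catalysed O-vinylation.
2. Ring B is built, not bought. It is a 1,2,4-trioxygenated benzene (2'-O para to the 5'-OMe, 4'-OMe beside it, H on C3' and C6', chromone on C1' ortho to the 2'-O), which is the pattern a Dötz benzannulation gives from a methoxy(1-methoxyvinyl)carbene chromium complex, one CO and a terminal 2-ethynylchromone (new bonds C5'–C6', C1'–C2', C2'–C3').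
3. The 2-ethynylchromone (rings A, C, E) comes from a 2-formylchromone by Ohira–Bestmann homologation; the aldehyde comes from Claisen condensation of the ring A methyl ketone with ethyl diethoxyacetate, C-alkylation of the diketone with 1,2-dibromo-3-methylbut-2-ene and acid cyclodehydration.
4. Ring E is closed with 3-methylbut-2-enal on a C-prenylated, selectively O-methylated phloroacetophenone.
5. Order of ring formation: A (bought) → E → C → B → D.

Key step: step 14

Remark on the chemistry: the target has no stereocentre and no stereogenic double bond (both exocyclic alkenes end in CMe2), so no stereocontrol is needed; the two stereocentres met on the way (the dibromo ester in step 7, the alkylated diketone in step 10) are racemic and are erased in the next operation.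

**Route**

Step 1
Reactants: 1 2,4,6-trihydroxyacetophenone; 2 1-bromo-3-methylbut-2-ene (prenyl bromide)
Product: 3 1-[2,4,6-trihydroxy-3-(3-methylbut-2-enyl)phenyl]ethanone
Conditions: 2 (1.0 equiv), DBU, THF, 0 °C to rt
Reagents that add atoms: none
Why: C-alkylation of the phloroglucinol-type phenoxide by the allylic bromide (direct C-prenylation); the two free ring carbons are equivalent, and limiting the bromide should hold the reaction at mono-alkylation.

Step 2
Reactants: 3 1-[2,4,6-trihydroxy-3-(3-methylbut-2-enyl)phenyl]ethanone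
Product: 4 1-[2-hydroxy-4,6-bis(methoxymethoxy)-3-(3-methylbut-2-enyl)phenyl]ethanone
Conditions: MOMCl (2.3 equiv), i-Pr2NEt, CH2Cl2, 0 °C to rt
Reagents that add atoms: chloromethyl methyl ether, COCCl
Why: Williamson-type MOM ether formation takes the unchelated 4-OH and then the less hindered of the two hydrogen-bonded ortho-hydroxyls (6-OH), so the 2-OH wedged between the acetyl and prenyl groups should stay free.

Step 3
Reactants: 4 1-[2-hydroxy-4,6-bis(methoxymethoxy)-3-(3-methylbut-2-enyl)phenyl]ethanone
Product: 5 1-[2-methoxy-4,6-bis(methoxymethoxy)-3-(3-methylbut-2-enyl)phenyl]ethanone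
Conditions: MeI, K2CO3, DMF, 40 °C
Reagents that add atoms: iodomethane, CI
Why: Williamson O-methylation of the one remaining (chelated, hindered) phenol is driven by the polar solvent and excess MeI, and fixes the future 5-OMe next to the prenyl group.

Step 4
Reactants: 5 1-[2-methoxy-4,6-bis(methoxymethoxy)-3-(3-methylbut-2-enyl)phenyl]ethanone
Product: 6 1-[4,6-dihydroxy-2-methoxy-3-(3-methylbut-2-enyl)phenyl]ethanone
Conditions: conc. HCl (cat.), MeOH, 40 °C
Reagents that add atoms: none
Why: Acid-catalysed acetal exchange with methanol removes both MOM ethers under conditions mild enough that the prenyl group should not add to the neighbouring phenol (chroman formation).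

Step 5
Reactants: 6 1-[4,6-dihydroxy-2-methoxy-3-(3-methylbut-2-enyl)phenyl]ethanone; 7 3-methylbut-2-enal
Product: 8 1-[5-hydroxy-7-methoxy-2,2-dimethyl-8-(3-methylbut-2-enyl)-2H-chromen-6-yl]ethanone
Conditions: 7 (2 equiv), ethylenediammonium diacetate (20 mol%), xylene, 140 °C
Reagents that add atoms: none
Why: Amine-salt-catalysed condensation of the enal at C5, the only free ring carbon, gives an ortho-quinone methide that closes ring E by oxa-6π-electrocyclisation through the unchelated 4-oxygen (chromenylation of resorcinol-type acylphenols), which leaves the hydrogen-bonded 6-OH for the pyrone.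

Step 6
Reactants: 8 1-[5-hydroxy-7-methoxy-2,2-dimethyl-8-(3-methylbut-2-enyl)-2H-chromen-6-yl]ethanone; 9 ethyl 2,2-diethoxyacetate
Product: 10 4,4-diethoxy-1-[5-hydroxy-7-methoxy-2,2-dimethyl-8-(3-methylbut-2-enyl)-2H-chromen-6-yl]butane-1,3-dione
Conditions: LiN(SiMe3)2 (3.3 equiv), THF, −78 °C; then 9, −78 °C to rt; AcOH quench
Reagents that add atoms: none
Why: Crossed Claisen condensation: the phenoxide/enolate dianion of 8 attacks the activated α,α-dialkoxy ester, and the product is held as its diketonate, which prevents a second acylation.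

Step 7
Reactants: 11 ethyl 3-methylbut-2-enoate
Product: 13 ethyl 2-bromo-3-methylbut-2-enoate, via ethyl 2,3-dibromo-3-methylbutanoate 12 (not isolated)
Conditions: Br2, CH2Cl2, 0 °C; then Et3N, 0 °C to rt
Reagents that add atoms: bromine, BrBr
Why: Electrophilic bromine addition across the enoate followed by amine-induced E1cB loss of HBr (the α-H is the acidic one) gives the α-bromoenoate, which has no E/Z issue because the β-carbon carries two methyls.

Step 8
Reactants: 13 ethyl 2-bromo-3-methylbut-2-enoate
Product: 14 2-bromo-3-methylbut-2-en-1-ol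
Conditions: i-Bu2AlH (2.2 equiv), CH2Cl2, −78 °C; then aqueous work-up
Reagents that add atoms: none
Why: Low-temperature 1,2-reduction of the conjugated ester by the aluminium hydride stops at the allylic alcohol and leaves the vinylic C–Br bond alone.

Step 9
Reactants: 14 2-bromo-3-methylbut-2-en-1-ol
Product: 15 1,2-dibromo-3-methylbut-2-ene
Conditions: PBr3 (0.4 equiv), Et2O, 0 °C
Reagents that add atoms: phosphorus tribromide, BrP(Br)Br
Why: PBr3 converts the primary allylic alcohol into the bromide through its phosphite (SN2), and the primary allylic bromide is also the thermodynamically preferred allylic isomer.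

Step 10
Reactants: 10 4,4-diethoxy-1-[5-hydroxy-7-methoxy-2,2-dimethyl-8-(3-methylbut-2-enyl)-2H-chromen-6-yl]butane-1,3-dione; 15 1,2-dibromo-3-methylbut-2-ene
Product: 16 2-(2-bromo-3-methylbut-2-enyl)-4,4-diethoxy-1-[5-hydroxy-7-methoxy-2,2-dimethyl-8-(3-methylbut-2-enyl)-2H-chromen-6-yl]butane-1,3-dione (racemic)
Conditions: 15 (1.1 equiv), K2CO3 (1.5 equiv), acetone, 45 °C
Reagents that add atoms: none
Why: The soft potassium diketonate is C-alkylated by the primary allylic bromide (SN2), while the vinylic bromide is inert and the hydrogen-bonded phenol is a poor nucleophile; the new stereocentre is racemic and disappears in step 11.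

Step 11
Reactants: 16 2-(2-bromo-3-methylbut-2-enyl)-4,4-diethoxy-1-[5-hydroxy-7-methoxy-2,2-dimethyl-8-(3-methylbut-2-enyl)-2H-chromen-6-yl]butane-1,3-dione
Product: 18 3-(2-bromo-3-methylbut-2-enyl)-5-methoxy-8,8-dimethyl-6-(3-methylbut-2-enyl)-4-oxo-4H,8H-pyrano[2,3-f]chromene-2-carbaldehyde, via 2-(diethoxymethyl)chromone acetal 17 (not isolated)
Conditions: p-TsOH·H2O (10 mol%), toluene, 60 °C; then 1 M HCl, THF, rt
Reagents that add atoms: water, O
Why: Acid-catalysed cyclodehydration (the phenol adds to the ketone next to the acetal, 6-exo-trig, then water is lost) builds the 4-pyrone ring C, and aqueous acid then hydrolyses the diethyl acetal to the 2-carbaldehyde.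

Step 12
Reactants: 18 3-(2-bromo-3-methylbut-2-enyl)-5-methoxy-8,8-dimethyl-6-(3-methylbut-2-enyl)-4-oxo-4H,8H-pyrano[2,3-f]chromene-2-carbaldehyde
Product: 19 3-(2-bromo-3-methylbut-2-enyl)-2-ethynyl-5-methoxy-8,8-dimethyl-6-(3-methylbut-2-enyl)-4H,8H-pyrano[2,3-f]chromen-4-one
Conditions: dimethyl (1-diazo-2-oxopropyl)phosphonate (1.3 equiv), K2CO3 (2 equiv), MeOH/THF, 0 °C to rt
Reagents that add atoms: dimethyl (1-diazo-2-oxopropyl)phosphonate, CC(=O)C(=[N+]=[N-])P(=O)(OC)OC
Why: Seyferth–Gilbert homologation with the Ohira–Bestmann reagent: methanolysis gives the diazomethylphosphonate anion, whose Horner–Wadsworth–Emmons-type addition to the aldehyde and loss of N2 give an alkylidene carbene that rearranges by 1,2-H shift to the terminal alkyne; a cold, short reaction should spare the pyrone.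

Step 13
Reactants: 20 methyl vinyl ether; 21 hexacarbonylchromium, Cr(CO)6
Product: 24 pentacarbonyl[methoxy(1-methoxyvinyl)carbene]chromium, via 1-methoxyvinyllithium 22 (not isolated), via lithium pentacarbonyl(2-methoxyacryloyl)chromate 23 (not isolated)
Conditions: t-BuLi, THF, −78 to 0 °C; Cr(CO)6, THF, −78 °C to rt; then MeOTf, CH2Cl2, 0 °C (argon)
Reagents that add atoms: methyl trifluoromethanesulfonate, COS(=O)(=O)C(F)(F)F
Why: Fischer carbene synthesis: α-lithiation of the vinyl ether, addition of the vinyllithium to a CO ligand of Cr(CO)6 and O-methylation of the acylchromate with a hard methylating agent, as for the cyclic analogue made from 2-lithiodihydropyran.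

Step 14
Reactants: 19 3-(2-bromo-3-methylbut-2-enyl)-2-ethynyl-5-methoxy-8,8-dimethyl-6-(3-methylbut-2-enyl)-4H,8H-pyrano[2,3-f]chromen-4-one; 24 pentacarbonyl[methoxy(1-methoxyvinyl)carbene]chromium
Product: 26 3-(2-bromo-3-methylbut-2-enyl)-2-(2-hydroxy-4,5-dimethoxyphenyl)-5-methoxy-8,8-dimethyl-6-(3-methylbut-2-enyl)-4H,8H-pyrano[2,3-f]chromen-4-one, via Cr(CO)3 η6-arene complex of this phenol 25 (not isolated)
Conditions: 24 (1.5 equiv), THF (degassed, 0.05 M), 55 °C; then air, daylight, Et2O, rt
Reagents that add atoms: none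
Why: Thermal loss of one CO from 24 lets the terminal alkyne of 19 coordinate and insert into the Cr=C bond with its CH carbon bonded to the carbene carbon; CO then inserts to give a chromium-bound dienylketene, which closes by 6π-electrocyclisation and tautomerises to the Cr(CO)3-bound 4-methoxyphenol 25, and air and light release 26. This is the Dötz benzannulation of an alkenyl(alkoxy)carbene complex of zerovalent chromium with a terminal alkyne, applied here to an acceptor-substituted chromon-2-yl alkyne, a class of alkyne (conjugated, ynone-like) that is known to react, if more slowly. Ring B is the only ring closed, by 6π-electrocyclic (formally [3+2+1]) closure: the carbene carbon becomes C5', the vinyl carbons C4' and C3', the alkyne carbons C6' and C1', and a CO ligand C2' with its hydroxyl, so that C5'–C6', C1'–C2' and C2'–C3' are the new bonds. No stereocentre is formed. The step needs the insertion regiochemistry that puts the chromonyl group next to the CO-derived carbon, which the steric difference between H and the bulky 3-substituted chromon-2-yl group of a terminal alkyne secures; it also needs phenol rather than indene or furan formation, which a methoxy(alkenyl) chromium carbene in THF at moderate temperature favours. The vinyl bromide, the prenyl and chromene alkenes and the pyrone carbonyl should not react with the carbene complex under these conditions.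

Step 15
Reactants: 26 3-(2-bromo-3-methylbut-2-enyl)-2-(2-hydroxy-4,5-dimethoxyphenyl)-5-methoxy-8,8-dimethyl-6-(3-methylbut-2-enyl)-4H,8H-pyrano[2,3-f]chromen-4-one
Product: 27 target CNP0192589.0 (oxepine ring D closed between the 2'-oxygen and the former C–Br carbon, isopropylidene exocyclic)
Conditions: CuI (20 mol%), 1,10-phenanthroline (40 mol%), Cs2CO3 (2 equiv), toluene, 110 °C
Reagents that add atoms: none
Why: Ullmann-type copper-catalysed C(sp2)–O coupling of the caesium phenoxide with the vinyl bromide; the two reacting centres are held close by the chromone C2–C3 bond and the C2–C1' biaryl bond, so the seven-membered ring D should close intramolecularly with the isopropylidene group left exocyclic.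

**Compound list**

1 | 2,4,6-trihydroxyacetophenone | CC(=O)c1c(O)cc(O)cc1O | starting material
2 | 1-bromo-3-methylbut-2-ene | CC(C)=CCBr | starting material
3 | 1-[2,4,6-trihydroxy-3-(3-methylbut-2-enyl)phenyl]ethanone | CC(=O)c1c(O)cc(O)c(CC=C(C)C)c1O | intermediate
4 | 1-[2-hydroxy-4,6-bis(methoxymethoxy)-3-(3-methylbut-2-enyl)phenyl]ethanone | CC(=O)c1c(OCOC)cc(OCOC)c(CC=C(C)C)c1O | intermediate
5 | 1-[2-methoxy-4,6-bis(methoxymethoxy)-3-(3-methylbut-2-enyl)phenyl]ethanone | CC(=O)c1c(OCOC)cc(OCOC)c(CC=C(C)C)c1OC | intermediate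
6 | 1-[4,6-dihydroxy-2-methoxy-3-(3-methylbut-2-enyl)phenyl]ethanone | CC(=O)c1c(O)cc(O)c(CC=C(C)C)c1OC | intermediate
7 | 3-methylbut-2-enal | CC(C)=CC=O | starting material
8 | 1-[5-hydroxy-7-methoxy-2,2-dimethyl-8-(3-methylbut-2-enyl)-2H-chromen-6-yl]ethanone | CC(=O)c1c(O)c2C=CC(C)(C)Oc2c(CC=C(C)C)c1OC | intermediate
9 | ethyl 2,2-diethoxyacetate | CCOC(=O)C(OCC)OCC | starting material
10 | 4,4-diethoxy-1-[5-hydroxy-7-methoxy-2,2-dimethyl-8-(3-methylbut-2-enyl)-2H-chromen-6-yl]butane-1,3-dione | CCOC(OCC)C(=O)CC(=O)c1c(O)c2C=CC(C)(C)Oc2c(CC=C(C)C)c1OC | intermediate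
11 | ethyl 3-methylbut-2-enoate | CCOC(=O)C=C(C)C | starting material
12 | ethyl 2,3-dibromo-3-methylbutanoate (racemic) | CCOC(=O)C(Br)C(C)(C)Br | intermediate (not isolated)
13 | ethyl 2-bromo-3-methylbut-2-enoate | CCOC(=O)C(Br)=C(C)C | intermediate
14 | 2-bromo-3-methylbut-2-en-1-ol | CC(C)=C(Br)CO | intermediate
15 | 1,2-dibromo-3-methylbut-2-ene | CC(C)=C(Br)CBr | intermediate
16 | 2-(2-bromo-3-methylbut-2-enyl)-4,4-diethoxy-1-[5-hydroxy-7-methoxy-2,2-dimethyl-8-(3-methylbut-2-enyl)-2H-chromen-6-yl]butane-1,3-dione (racemic) | CCOC(OCC)C(=O)C(CC(Br)=C(C)C)C(=O)c1c(O)c2C=CC(C)(C)Oc2c(CC=C(C)C)c1OC | intermediate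
17 | 3-(2-bromo-3-methylbut-2-enyl)-2-(diethoxymethyl)-5-methoxy-8,8-dimethyl-6-(3-methylbut-2-enyl)-4H,8H-pyrano[2,3-f]chromen-4-one | CCOC(OCC)c1oc3c4c(c(CC=C(C)C)c(OC)c3c(=O)c1CC(Br)=C(C)C)OC(C)(C)C=C4 | intermediate (not isolated)
18 | 3-(2-bromo-3-methylbut-2-enyl)-5-methoxy-8,8-dimethyl-6-(3-methylbut-2-enyl)-4-oxo-4H,8H-pyrano[2,3-f]chromene-2-carbaldehyde | O=Cc1oc3c4c(c(CC=C(C)C)c(OC)c3c(=O)c1CC(Br)=C(C)C)OC(C)(C)C=C4 | intermediate
19 | 3-(2-bromo-3-methylbut-2-enyl)-2-ethynyl-5-methoxy-8,8-dimethyl-6-(3-methylbut-2-enyl)-4H,8H-pyrano[2,3-f]chromen-4-one | C#Cc1oc3c4c(c(CC=C(C)C)c(OC)c3c(=O)c1CC(Br)=C(C)C)OC(C)(C)C=C4 | intermediate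
20 | methyl vinyl ether | COC=C | starting material
21 | hexacarbonylchromium, Cr(CO)6 | O=C=[Cr](=C=O)(=C=O)(=C=O)(=C=O)=C=O | starting material
22 | 1-methoxyvinyllithium | [Li]C(=C)OC | intermediate (not isolated)
23 | lithium pentacarbonyl(2-methoxyacryloyl)chromate | [Li+].[O-]C(C(=C)OC)=[Cr](=C=O)(=C=O)(=C=O)(=C=O)=C=O | intermediate (not isolated)
24 | pentacarbonyl[methoxy(1-methoxyvinyl)carbene]chromium | COC(=C)C(OC)=[Cr](=C=O)(=C=O)(=C=O)(=C=O)=C=O | intermediate
25 | Cr(CO)3 complex of phenol 26, η6 on ring B (SMILES shows the arene beside the Cr(CO)3 fragment) | COc1cc(O)c(cc1OC)-c1oc3c4c(c(CC=C(C)C)c(OC)c3c(=O)c1CC(Br)=C(C)C)OC(C)(C)C=C4.O=C=[Cr](=C=O)=C=O | intermediate (not isolated)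
26 | 3-(2-bromo-3-methylbut-2-enyl)-2-(2-hydroxy-4,5-dimethoxyphenyl)-5-methoxy-8,8-dimethyl-6-(3-methylbut-2-enyl)-4H,8H-pyrano[2,3-f]chromen-4-one | COc1cc(O)c(cc1OC)-c1oc3c4c(c(CC=C(C)C)c(OC)c3c(=O)c1CC(Br)=C(C)C)OC(C)(C)C=C4 | intermediate
27 | CNP0192589.0: flavone with 5-OMe, 6-prenyl, 2,2-dimethylpyran ring E on C7–C8, 4',5'-dimethoxy ring B, and oxepine ring D (C3–CH2–C(=CMe2)–O–C2') | COc1cc2c(cc1OC)-c1oc3c4c(c(CC=C(C)C)c(OC)c3c(=O)c1CC(=C(C)C)O2)OC(C)(C)C=C4 | target

**Step count and risks**

Total steps: 15. Longest linear sequence: 11 steps (steps 1–6, 10–12, 14, 15).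

The three steps most likely to fail:

Step 14 (Dötz benzannulation). Insertion of the electron-poor chromonyl alkyne may be slower than thermal decay of the carbene complex, or the dienylketene may be diverted to cyclopentannulation or furan formation instead of closing to the phenol. The fallback brings ring B in ready-made by classical flavone chemistry and sets out from ketone 8. Claisen condensation of 8 (LiN(SiMe3)2, THF) with methyl 4,5-dimethoxy-2-(methoxymethoxy)benzoate F1 (the MOM ether of the commercial methyl salicylate) should give the 1,3-diketone 1-[4,5-dimethoxy-2-(methoxymethoxy)phenyl]-3-[5-hydroxy-7-methoxy-2,2-dimethyl-8-(3-methylbut-2-enyl)-2H-chromen-6-yl]propane-1,3-dione F2. C-alkylation with 15 (K2CO3, acetone) should give its 2-(2-bromo-3-methylbut-2-enyl) derivative F3. p-TsOH in MeOH at 50 °C should then close the pyrone through the free ring A hydroxyl and cleave the MOM ether, which comes back to the route at phenol 26.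

Step 15 (copper-catalysed closure of ring D). Activation of the hindered, tetrasubstituted vinyl bromide by the copper phenoxide may be slower than protodebromination or base-induced loss of HBr to an allene, and the seven-membered closure may not compete. The fallback reverses the polarity of the vinyl partner and sets out from 26. Miyaura borylation (PdCl2(dppf), B2pin2, KOAc, dioxane, 80 °C) should give the alkenyl pinacol boronate F4. Intramolecular Chan–Lam coupling of its phenol with the alkenyl boronate (Cu(OAc)2, pyridine, 4 Å sieves, air, CH2Cl2, rt) should then form the same O–C(sp2) bond and come back at target 27.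

Step 12 (Ohira–Bestmann homologation). Methoxide may add to the pyrone or to the newly formed conjugated alkyne, or open the pyrone ring, before homologation is complete. The fallback avoids basic methanol and sets out from aldehyde 18. Ramirez dibromo-olefination (CBr4, PPh3, CH2Cl2, 0 °C) should give the 2-(2,2-dibromovinyl)chromone F5. DBU in DMSO at rt should then convert it to the terminal alkyne by dehydrobromination to the bromoalkyne and halophilic removal of the second bromine, coming back at alkyne 19.

**Further compounds**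

F1 | step 14 | methyl 4,5-dimethoxy-2-(methoxymethoxy)benzoate | COCOc1cc(OC)c(OC)cc1C(=O)OC
F2 | step 14 | 1-[4,5-dimethoxy-2-(methoxymethoxy)phenyl]-3-[5-hydroxy-7-methoxy-2,2-dimethyl-8-(3-methylbut-2-enyl)-2H-chromen-6-yl]propane-1,3-dione | COCOc1cc(OC)c(OC)cc1C(=O)CC(=O)c1c(O)c2C=CC(C)(C)Oc2c(CC=C(C)C)c1OC
F3 | step 14 | 2-(2-bromo-3-methylbut-2-enyl)-1-[4,5-dimethoxy-2-(methoxymethoxy)phenyl]-3-[5-hydroxy-7-methoxy-2,2-dimethyl-8-(3-methylbut-2-enyl)-2H-chromen-6-yl]propane-1,3-dione (racemic) | COCOc1cc(OC)c(OC)cc1C(=O)C(CC(Br)=C(C)C)C(=O)c1c(O)c2C=CC(C)(C)Oc2c(CC=C(C)C)c1OC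
F4 | step 15 | 2-(2-hydroxy-4,5-dimethoxyphenyl)-5-methoxy-8,8-dimethyl-6-(3-methylbut-2-enyl)-3-[3-methyl-2-(4,4,5,5-tetramethyl-1,3,2-dioxaborolan-2-yl)but-2-enyl]-4H,8H-pyrano[2,3-f]chromen-4-one | COc1cc(O)c(cc1OC)-c1oc3c4c(c(CC=C(C)C)c(OC)c3c(=O)c1CC(B2OC(C)(C)C(C)(C)O2)=C(C)C)OC(C)(C)C=C4
F5 | step 12 | 3-(2-bromo-3-methylbut-2-enyl)-2-(2,2-dibromovinyl)-5-methoxy-8,8-dimethyl-6-(3-methylbut-2-enyl)-4H,8H-pyrano[2,3-f]chromen-4-one | BrC(Br)=Cc1oc3c4c(c(CC=C(C)C)c(OC)c3c(=O)c1CC(Br)=C(C)C)OC(C)(C)C=C4
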